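**Retrosynthetic overview**
1. Target 17 ← removal of two MOM ethers ← chemoselective hydrogenation of E-chalcone 15 ← Claisen–Schmidt condensation of ring A methyl ketone 9 with ring B aldehyde 14 (from 5-bromovanillin by demethylation, selective 4-O-methylation and Stille prenylation).
2. Ketone 9 ← chroman 8, whose pyran ring is cut at two C–C bonds, aryl C4a–C4 and C3–C2 (the quaternary carbon), giving the fibrate-type acid 4 and a two-carbon unit, diphenyl(vinyl)sulfonium triflate 5 (decarboxylative radical addition, then intramolecular phenoxide C-alkylation).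
3. Acid 4 ← phloroacetophenone 1 by O-alkylation of the 4-OH with ethyl 2-bromo-2-methylpropanoate and saponification.
4. Enabling feature: in 4 the ether oxygen is para to the acetyl group on a 3,5-dihydroxyphenyl ring, so ring carbons C2 and C6 (ortho to the ether oxygen, each ortho and para to a free OH) are homotopic phloroglucinol-type carbon nucleophiles and the neighbouring OH supplies proton and phenoxide; annulation at either carbon can only give the 6-acyl-5,7-dihydroxy-2,2-dimethylchroman.
5. Ring order: both benzene rings are bought; the pyran ring is the only ring made (step 3).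

Key step: step 3

Remark on the chemistry: the target has no stereocentre and no stereogenic double bond, so the only stereo-defined compound on the route is E-chalcone 15; reagents 5 and 13 are taken as purchased.

**Step 1**
Reactants: 1 1-(2,4,6-trihydroxyphenyl)ethan-1-one (phloroacetophenone); 2 ethyl 2-bromo-2-methylpropanoate
Product: 3 ethyl 2-(4-acetyl-3,5-dihydroxyphenoxy)-2-methylpropanoate
Conditions: K2CO3 (1.1 equiv), DMF, 70 °C
Reagents that add atoms: none
Why: Williamson-type O-alkylation with an α-bromoisobutyrate as in fibrate synthesis; the 4-OH (para to the acetyl group, not hydrogen-bonded to the carbonyl) is the most acidic and least hindered hydroxyl, so one equivalent of base should ionise and alkylate it while the two chelated ortho hydroxyls stay free.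

**Step 2**
Reactants: 3 ethyl 2-(4-acetyl-3,5-dihydroxyphenoxy)-2-methylpropanoate
Product: 4 2-(4-acetyl-3,5-dihydroxyphenoxy)-2-methylpropanoic acid
Conditions: LiOH·H2O (4 equiv), THF/MeOH/H2O, 40 °C; then 1 M HCl to pH 2
Reagents that add atoms: lithium hydroxide, [Li+].[OH-]
Why: Saponification (acyl–oxygen cleavage by hydroxide) of the ester; aryl ether, ketone and phenols are inert to aqueous base and the acid is released on acidification.

**Step 3**
Reactants: 4 2-(4-acetyl-3,5-dihydroxyphenoxy)-2-methylpropanoic acid; 5 diphenyl(vinyl)sulfonium trifluoromethanesulfonate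
Product: 8 1-(5,7-dihydroxy-2,2-dimethyl-3,4-dihydro-2H-chromen-6-yl)ethan-1-one, via sulfur ylide 6 (not isolated), via alkylsulfonium phenoxide inner salt 7 (not isolated)
Conditions: 4CzIPN (2,4,5,6-tetrakis(carbazol-9-yl)isophthalonitrile, 3 mol%), K2HPO4 (1.2 equiv), 5 (1.3 equiv), degassed MeCN/H2O 9:1 (0.05 M), blue LEDs (450 nm), 25 °C; then 45 °C in the dark
Reagents that add atoms: none
Why: Proposed new method: a decarboxylative radical–polar crossover (4+2) annulation in which photoexcited 4CzIPN oxidises the carboxylate of 4 (the only group ionised by the phosphate buffer), loss of CO2 gives the nucleophilic tertiary α-aryloxyalkyl radical, and this adds to the terminal CH2 of the electron-poor vinylsulfonium 5 (first new C–C bond, at the quaternary carbon); the resulting α-sulfonium radical is reduced by the reduced photocatalyst to ylide 6, which closes the catalytic cycle without external oxidant or reductant. Proton transfer from the phenol side gives the primary alkylsulfonium phenoxide 7, whose ring carbon ortho to the ether oxygen displaces diphenyl sulfide in a 6-exo-tet SN2 C-alkylation that closes the pyran ring (second new C–C bond, aryl–CH2), followed by proton loss to restore the arene. The closest known reaction types are the photoredox decarboxylative Giese addition of α-aryloxyisobutyric acids to electron-poor alkenes, photoredox radical–polar crossover cyclisations, and annulations of two-site nucleophiles with diphenyl(vinyl)sulfonium triflate by conjugate addition, ylide protonation and intramolecular SN2 displacement; new here is that the first nucleophile is a carbon radical and the second an aryl carbon. No stereocentre is formed. The step needs C- over O-alkylation and one ring-fusion regiochemistry: only ring carbons C2 and C6 reach the sulfonium carbon through a six-membered transition state (a phenoxide oxygen would need an eight-membered one), these two carbons are homotopic, each is ortho and para to an oxygen donor, and the gem-dimethyl group favours closure, so only the 6-acetyl-5,7-dihydroxychroman should form.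

**Step 4**
Reactants: 8 1-(5,7-dihydroxy-2,2-dimethyl-3,4-dihydro-2H-chromen-6-yl)ethan-1-one
Product: 9 1-[5,7-bis(methoxymethoxy)-2,2-dimethyl-3,4-dihydro-2H-chromen-6-yl]ethan-1-one
Conditions: NaH (2.5 equiv), MOMCl (3 equiv), DMF, 0 °C to rt
Reagents that add atoms: chloromethyl methyl ether (MOMCl), COCCl
Why: Double Williamson etherification of the sodium phenoxides; blocking both hydroxyls ortho to the acetyl group keeps the enolate reactive and prevents flavanone formation in the later condensation.

**Step 5**
Reactants: 10 3-bromo-4-hydroxy-5-methoxybenzaldehyde (5-bromovanillin)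
Product: 11 3-bromo-4,5-dihydroxybenzaldehyde
Conditions: AlCl3 (1.1 equiv), pyridine (4.5 equiv), CH2Cl2, reflux; then 2 M HCl
Reagents that add atoms: none
Why: Lewis acid-assisted O-demethylation of a guaiacol, in which aluminium bound to the free hydroxyl chelates the neighbouring methoxy oxygen and pyridine removes the methyl group by SN2, leaving aldehyde and bromide untouched.

**Step 6**
Reactants: 11 3-bromo-4,5-dihydroxybenzaldehyde
Product: 12 3-bromo-5-hydroxy-4-methoxybenzaldehyde
Conditions: MeI (1.05 equiv), Li2CO3 (1.2 equiv), DMF, 40 °C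
Reagents that add atoms: iodomethane, CI
Why: Selective Williamson methylation of a catechol mono-anion; the 4-OH para to the formyl group and ortho to bromine is the more acidic one, so with a weak base it alone should be ionised and methylated.

**Step 7**
Reactants: 12 3-bromo-5-hydroxy-4-methoxybenzaldehyde; 13 tributyl(3-methylbut-2-en-1-yl)stannane
Product: 14 3-hydroxy-4-methoxy-5-(3-methylbut-2-en-1-yl)benzaldehyde
Conditions: Pd(PPh3)4 (5 mol%), DMF, 100 °C
Reagents that add atoms: none
Why: Stille cross-coupling of an aryl bromide with a prenylstannane, which should deliver the linear prenyl group by reductive elimination at the less hindered allyl terminus and tolerates the free phenol and the aldehyde.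

**Step 8**
Reactants: 9 1-[5,7-bis(methoxymethoxy)-2,2-dimethyl-3,4-dihydro-2H-chromen-6-yl]ethan-1-one; 14 3-hydroxy-4-methoxy-5-(3-methylbut-2-en-1-yl)benzaldehyde
Product: 15 (2E)-1-[5,7-bis(methoxymethoxy)-2,2-dimethyl-3,4-dihydro-2H-chromen-6-yl]-3-[3-hydroxy-4-methoxy-5-(3-methylbut-2-en-1-yl)phenyl]prop-2-en-1-one
Conditions: KOH (10 equiv), EtOH/H2O, rt to 40 °C; then 1 M HCl to pH 6 at 0 °C
Reagents that add atoms: none
Why: Claisen–Schmidt aldol condensation; the ketone enolate adds to the aldehyde (its phenoxide is meta to the formyl group and does not deactivate it) and E1cB dehydration should give the thermodynamically favoured E-enone.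

**Step 9**
Reactants: 15 (2E)-1-[5,7-bis(methoxymethoxy)-2,2-dimethyl-3,4-dihydro-2H-chromen-6-yl]-3-[3-hydroxy-4-methoxy-5-(3-methylbut-2-en-1-yl)phenyl]prop-2-en-1-one
Product: 16 1-[5,7-bis(methoxymethoxy)-2,2-dimethyl-3,4-dihydro-2H-chromen-6-yl]-3-[3-hydroxy-4-methoxy-5-(3-methylbut-2-en-1-yl)phenyl]propan-1-one
Conditions: H2 (1 atm), RhCl(PPh3)3 (5 mol%), toluene/EtOH 1:1, rt
Reagents that add atoms: none
Why: Homogeneous hydrogenation with RhCl(PPh3)3 should reduce the unhindered trans-disubstituted enone double bond much faster than the trisubstituted prenyl double bond and leave ketone, aryl ethers and MOM groups untouched.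

**Step 10**
Reactants: 16 1-[5,7-bis(methoxymethoxy)-2,2-dimethyl-3,4-dihydro-2H-chromen-6-yl]-3-[3-hydroxy-4-methoxy-5-(3-methylbut-2-en-1-yl)phenyl]propan-1-one
Product: 17 1-(5,7-dihydroxy-2,2-dimethyl-3,4-dihydro-2H-chromen-6-yl)-3-[3-hydroxy-4-methoxy-5-(3-methylbut-2-en-1-yl)phenyl]propan-1-one
Conditions: 3 M aq HCl/MeOH 1:5, 45 °C
Reagents that add atoms: none
Why: Acid-catalysed acetal exchange should remove both MOM ethers (assisted by the ortho carbonyl group) as dimethoxymethane; the prenyl group has no ortho hydroxyl to cyclise onto and the tertiary aryl ether of the chroman is stable at this acidity.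

**Compound list**
1 | 1-(2,4,6-trihydroxyphenyl)ethan-1-one (phloroacetophenone) | CC(=O)c1c(O)cc(O)cc1O | starting material
2 | ethyl 2-bromo-2-methylpropanoate | CCOC(=O)C(C)(C)Br | starting material
3 | ethyl 2-(4-acetyl-3,5-dihydroxyphenoxy)-2-methylpropanoate | CCOC(=O)C(C)(C)Oc1cc(O)c(C(C)=O)c(O)c1 | intermediate
4 | 2-(4-acetyl-3,5-dihydroxyphenoxy)-2-methylpropanoic acid | CC(=O)c1c(O)cc(OC(C)(C)C(=O)O)cc1O | intermediate
5 | diphenyl(vinyl)sulfonium trifluoromethanesulfonate | C=C[S+](c1ccccc1)c1ccccc1.[O-]S(=O)(=O)C(F)(F)F | starting material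
6 | sulfur ylide, diphenylsulfonium 3-(4-acetyl-3,5-dihydroxyphenoxy)-3-methylbutan-1-ide | CC(=O)c1c(O)cc(OC(C)(C)C[CH-][S+](c2ccccc2)c2ccccc2)cc1O | intermediate
7 | [3-(4-acetyl-3-hydroxy-5-oxidophenoxy)-3-methylbutyl]diphenylsulfonium, inner salt | CC(=O)c1c(O)cc(OC(C)(C)CC[S+](c2ccccc2)c2ccccc2)cc1[O-] | intermediate
8 | 1-(5,7-dihydroxy-2,2-dimethyl-3,4-dihydro-2H-chromen-6-yl)ethan-1-one | CC(=O)c1c(O)cc2c(c1O)CCC(C)(C)O2 | intermediate
9 | 1-[5,7-bis(methoxymethoxy)-2,2-dimethyl-3,4-dihydro-2H-chromen-6-yl]ethan-1-one | CC(=O)c1c(OCOC)cc2c(c1OCOC)CCC(C)(C)O2 | intermediate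
10 | 3-bromo-4-hydroxy-5-methoxybenzaldehyde (5-bromovanillin) | COc1cc(C=O)cc(Br)c1O | starting material
11 | 3-bromo-4,5-dihydroxybenzaldehyde | O=Cc1cc(O)c(O)c(Br)c1 | intermediate
12 | 3-bromo-5-hydroxy-4-methoxybenzaldehyde | COc1c(O)cc(C=O)cc1Br | intermediate
13 | tributyl(3-methylbut-2-en-1-yl)stannane | CCCC[Sn](CCCC)(CCCC)CC=C(C)C | starting material
14 | 3-hydroxy-4-methoxy-5-(3-methylbut-2-en-1-yl)benzaldehyde | COc1c(O)cc(C=O)cc1CC=C(C)C | intermediate
15 | (2E)-1-[5,7-bis(methoxymethoxy)-2,2-dimethyl-3,4-dihydro-2H-chromen-6-yl]-3-[3-hydroxy-4-methoxy-5-(3-methylbut-2-en-1-yl)phenyl]prop-2-en-1-one | COc1c(O)cc(/C=C/C(=O)c2c(OCOC)cc3c(c2OCOC)CCC(C)(C)O3)cc1CC=C(C)C | intermediate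
16 | 1-[5,7-bis(methoxymethoxy)-2,2-dimethyl-3,4-dihydro-2H-chromen-6-yl]-3-[3-hydroxy-4-methoxy-5-(3-methylbut-2-en-1-yl)phenyl]propan-1-one | COc1c(O)cc(CCC(=O)c2c(OCOC)cc3c(c2OCOC)CCC(C)(C)O3)cc1CC=C(C)C | intermediate
17 | 1-(5,7-dihydroxy-2,2-dimethyl-3,4-dihydro-2H-chromen-6-yl)-3-[3-hydroxy-4-methoxy-5-(3-methylbut-2-en-1-yl)phenyl]propan-1-one | COc1c(O)cc(CCC(=O)c2c(O)cc3c(c2O)CCC(C)(C)O3)cc1CC=C(C)C | target

**Step count and risks**
Total steps: 10. Longest linear sequence: 7 (steps 1, 2, 3, 4, 8, 9, 10).

Steps most likely to fail: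

1. Step 3. The α-sulfonium radical may attack the ring or abstract hydrogen before it is reduced. The carboxylate or a phenoxide may add to 5 in a polar conjugate addition without light. The alkylsulfonium may lose diphenyl sulfide by β-elimination instead of closing the ring. The fallback uses known chemistry, sets out from 1 and comes back at 8. Compound 1 would be O-alkylated at the 4-OH with 3-chloro-3-methylbut-1-yne (K2CO3, KI, acetone, reflux) to give 1-{2,6-dihydroxy-4-[(2-methylbut-3-yn-2-yl)oxy]phenyl}ethan-1-one F1. Heating F1 (xylene, 140 °C) should give 1-(5,7-dihydroxy-2,2-dimethyl-2H-chromen-6-yl)ethan-1-one F2 by aromatic propargyl Claisen rearrangement, 1,5-hydrogen shift and oxa-6π electrocyclisation; the two ortho carbons are again equivalent. Hydrogenation of the chromene double bond (H2, Pd on carbon, EtOAc, rt) would then give 8.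

2. Step 1. Loss of HBr from 2 to ethyl methacrylate may outrun substitution by the weakly nucleophilic para-acyl phenoxide, or alkylation may spread to the ortho hydroxyls. The fallback sets out from 1 and comes back at 4. A Bargellini three-component reaction (acetone as solvent and reactant, CHCl3, powdered NaOH, 0 to 40 °C; then 2 M HCl) would build the α-aryloxyisobutyric acid in one operation: the phenoxide opens the gem-dichloroepoxide formed from acetone and the trichloromethyl anion, and the acyl chloride is hydrolysed. This gives 4 directly and makes no compound outside the list (F0).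

3. Step 9. Competitive saturation or migration of the prenyl double bond, or slow turnover on the hindered enone, may erode chemoselectivity. The fallback changes the order of events so that no prenyl group is present during the reduction; it sets out from 9 and 12 and comes back at 16. Claisen–Schmidt condensation of 9 with 12 (KOH, EtOH/H2O) would give (2E)-1-[5,7-bis(methoxymethoxy)-2,2-dimethyl-3,4-dihydro-2H-chromen-6-yl]-3-(3-bromo-5-hydroxy-4-methoxyphenyl)prop-2-en-1-one F3. Hydrogenation (H2, RhCl(PPh3)3, toluene/EtOH), now without a second alkene, would give 1-[5,7-bis(methoxymethoxy)-2,2-dimethyl-3,4-dihydro-2H-chromen-6-yl]-3-(3-bromo-5-hydroxy-4-methoxyphenyl)propan-1-one F4. Stille coupling of F4 with 13 (Pd(PPh3)4, DMF, 100 °C) would then give 16.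

**Further compounds**
F1 | step 3 | 1-{2,6-dihydroxy-4-[(2-methylbut-3-yn-2-yl)oxy]phenyl}ethan-1-one | CC(=O)c1c(O)cc(OC(C)(C)C#C)cc1O
F2 | step 3 | 1-(5,7-dihydroxy-2,2-dimethyl-2H-chromen-6-yl)ethan-1-one | CC(=O)c1c(O)cc2c(c1O)C=CC(C)(C)O2
F0 | step 1 | none | none
F3 | step 9 | (2E)-1-[5,7-bis(methoxymethoxy)-2,2-dimethyl-3,4-dihydro-2H-chromen-6-yl]-3-(3-bromo-5-hydroxy-4-methoxyphenyl)prop-2-en-1-one | COc1c(O)cc(/C=C/C(=O)c2c(OCOC)cc3c(c2OCOC)CCC(C)(C)O3)cc1Br
F4 | step 9 | 1-[5,7-bis(methoxymethoxy)-2,2-dimethyl-3,4-dihydro-2H-chromen-6-yl]-3-(3-bromo-5-hydroxy-4-methoxyphenyl)propan-1-one | COc1c(O)cc(CCC(=O)c2c(OCOC)cc3c(c2OCOC)CCC(C)(C)O3)cc1Br
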